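**Retrosynthetic overview**
1. The target is a head-to-tail ether dimer of one monomer, (3R,4R)-4,6,8-trihydroxy-7-methoxy-3-methylisochroman-1-one. Cut the benzylic C4–O–C6' aryl ether: the 4S centre of unit A (trans, ether-bearing) is the SN2-inverted 4R carbinol of the cis monomer, and the 6-OH of a second monomer (unit B, cis 4-OH kept) is the nucleophile. This is the last step.
2. Monomer ⇐ its MOM/acetate-protected form ⇐ methyl 6-[(E)-propenyl]benzoate: one enantioselective net-syn oxylactonisation closes the lactone and sets C3 and C4.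
3. Propenyl benzoate ⇐ benzoic acid (carboxylate-directed ortho C–H allylation, then isomerisation) ⇐ bis-MOM 2-methoxyresorcinol (ortho-lithiation, CO2).
4. Ring order: the arene is bought; the lactone ring is formed once, on the monomer; the dimerisation forms no ring.

Assumption: the lactate-derived iodane of step 5 is a known reagent (two operations from 2-iodoresorcinol and methyl (R)-lactate) and is not counted as a route step; its (S,S) form is taken to give the (3R,4R) lactone, and the (R,R) form is used instead if the first run shows the opposite sense.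

**Route**

Step 1
Reactants: 1 2-methoxybenzene-1,3-diol (2-methoxyresorcinol)
Product: 2 2-methoxy-1,3-bis(methoxymethoxy)benzene
Conditions: NaH (2.3 equiv), MOMCl (2.4 equiv), DMF, 0 °C → rt
Reagents that add atoms: chloromethyl methyl ether, COCCl
Why: Williamson-type O-alkylation of both phenoxides (MOM protection) gives an acetal that later directs lithiation and is removed by acid; no stereocentre is involved.

Step 2
Reactants: 2 2-methoxy-1,3-bis(methoxymethoxy)benzene
Product: 4 3-methoxy-2,4-bis(methoxymethoxy)benzoic acid, via aryllithium 3 (not isolated)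
Conditions: n-BuLi (1.1 equiv), THF, 0 °C, 1 h; CO2, −78 °C → rt; cold 1 M HCl to pH 3–4
Reagents that add atoms: n-butyllithium, [Li]CCCC (lithium of intermediate 3); carbon dioxide, O=C=O
Why: Directed ortho-metalation: the OMOM group steers lithiation to the only ortho C–H type (C4 and C6 are equivalent, C2 is blocked by OMe) and CO2 traps the aryllithium as the benzoic acid.

Step 3
Reactants: 4 3-methoxy-2,4-bis(methoxymethoxy)benzoic acid; 5 allyl acetate
Product: 7 methyl 6-allyl-3-methoxy-2,4-bis(methoxymethoxy)benzoate, via allyl acid 6 (not isolated)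
Conditions: [Ru(p-cymene)Cl2]2 (3 mol%), K3PO4 (2 equiv), allyl acetate (1.5 equiv), MeCN, 50 °C; then MeI (3 equiv), DMF, 40 °C
Reagents that add atoms: iodomethane, CI
Why: Carboxylate-directed ruthenium-catalysed ortho C–H allylation (cycloruthenation at the single free ortho C–H, insertion of allyl acetate, β-acetate elimination), followed in the same pot by SN2 O-methylation of the potassium carboxylate.

Step 4
Reactants: 7 methyl 6-allyl-3-methoxy-2,4-bis(methoxymethoxy)benzoate
Product: 8 methyl 3-methoxy-2,4-bis(methoxymethoxy)-6-[(E)-prop-1-en-1-yl]benzoate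
Conditions: RuHCl(CO)(PPh3)3 (2 mol%), toluene, 80 °C
Reagents that add atoms: none
Why: Ruthenium-hydride alkene isomerisation (hydrometalation, β-hydride elimination) moves the double bond into conjugation with the arene, and the thermodynamic E isomer dominates (expected E:Z above 15:1).

Step 5
Reactants: 8 methyl 3-methoxy-2,4-bis(methoxymethoxy)-6-[(E)-prop-1-en-1-yl]benzoate
Product: 9 (3R,4R)-4-acetoxy-7-methoxy-6,8-bis(methoxymethoxy)-3-methylisochroman-1-one
Conditions: (S,S)-lactate-derived aryl-λ3-iodane diacetate (1.2 equiv), BF3·OEt2 (2 equiv), AcOH (10 equiv), CH2Cl2, −80 → −40 °C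
Reagents that add atoms: dimethyl (2S,2'S)-2,2'-{[2-(diacetoxy-λ3-iodanyl)-1,3-phenylene]bis(oxy)}dipropanoate, COC(=O)[C@H](C)Oc1cccc(O[C@@H](C)C(=O)OC)c1I(OC(C)=O)OC(C)=O; acetic acid, CC(=O)O
Why: Hypervalent (trivalent) iodine endo-selective oxylactonisation, known for alkoxy-substituted o-(alk-1-enyl)benzoates: the chiral iodane activates one face of the E-alkene, acetic acid adds to the benzylic carbon anti to iodine, and the ester carbonyl then displaces the iodanyl group at C3 with inversion and loses its methyl, so net syn addition gives the cis (3R,4R) lactone with both stereocentres set by the reagent.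

Step 6
Reactants: 9 (3R,4R)-4-acetoxy-7-methoxy-6,8-bis(methoxymethoxy)-3-methylisochroman-1-one
Product: 11 (3R,4R)-4,6,8-trihydroxy-7-methoxy-3-methylisochroman-1-one, via diphenol acetate 10 (not isolated)
Conditions: 3 M HCl in MeOH, 0 °C → rt (MOM cleavage), then 45 °C (acetate methanolysis)
Reagents that add atoms: none
Why: Acid-catalysed acetal exchange removes both MOM groups and acid-catalysed transesterification then removes the acetate by acyl–oxygen cleavage, so no bond at C3 or C4 is broken, while the di-ortho-substituted, hydrogen-bonded lactone carbonyl is shielded from methanolysis.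

Step 7
Reactants: 11 (3R,4R)-4,6,8-trihydroxy-7-methoxy-3-methylisochroman-1-one (two molecules)
Product: 12 (3R,4R)-4,8-dihydroxy-6-{[(3R,4S)-6,8-dihydroxy-7-methoxy-3-methyl-1-oxoisochroman-4-yl]oxy}-7-methoxy-3-methylisochroman-1-one (CNP0139537.4)
Conditions: PPh3 (0.35 equiv), DIAD (0.35 equiv, added over 2 h), THF (0.3 M), 0 °C → rt; unreacted 11 recovered and recycled
Reagents that add atoms: none
Why: Proposed new method: protecting-group-free, head-to-tail Mitsunobu-type self-etherification of an unprotected hydroxy-diphenol, not shown on such a substrate; the PPh3/DIAD betaine is protonated by the 6-OH (para to the lactone carbonyl, pKa about 8, while the 8-OH stays locked in its hydrogen bond to C=O), the only sp3 hydroxyl (C4–OH) forms the alkoxyphosphonium ion, and the 6-phenoxide of a second molecule displaces Ph3P=O from benzylic C4 by SN2 with inversion (4R to 4S, trans ether; the pseudo-axial leaving group of the cis alcohol leaves the backside open), the C4 centre of the nucleophilic molecule being untouched; chain growth is held at the dimer by limiting the redox couple to 0.35 equiv (about one third of the C4–OH groups converted, statistical ceiling near 30 % dimer with about 40 % of 11 recoverable); closest known reactions: Mitsunobu etherification of secondary benzylic alcohols with phenols and the 4-O-selective Mitsunobu alkylation of 2,4-dihydroxybenzoates.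

**Compound list**
1 | 2-methoxybenzene-1,3-diol | COc1c(O)cccc1O | starting material
2 | 2-methoxy-1,3-bis(methoxymethoxy)benzene | COCOc1cccc(OCOC)c1OC | intermediate
3 | [3-methoxy-2,4-bis(methoxymethoxy)phenyl]lithium | [Li]c1ccc(OCOC)c(OC)c1OCOC | intermediate
4 | 3-methoxy-2,4-bis(methoxymethoxy)benzoic acid | OC(=O)c1ccc(OCOC)c(OC)c1OCOC | intermediate
5 | allyl acetate | CC(=O)OCC=C | starting material
6 | 6-allyl-3-methoxy-2,4-bis(methoxymethoxy)benzoic acid | OC(=O)c1c(CC=C)cc(OCOC)c(OC)c1OCOC | intermediate
7 | methyl 6-allyl-3-methoxy-2,4-bis(methoxymethoxy)benzoate | COC(=O)c1c(CC=C)cc(OCOC)c(OC)c1OCOC | intermediate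
8 | methyl 3-methoxy-2,4-bis(methoxymethoxy)-6-[(E)-prop-1-en-1-yl]benzoate | COC(=O)c1c(/C=C/C)cc(OCOC)c(OC)c1OCOC | intermediate
9 | (3R,4R)-4-acetoxy-7-methoxy-6,8-bis(methoxymethoxy)-3-methylisochroman-1-one | COCOc1cc2c(c(OCOC)c1OC)C(=O)O[C@H](C)[C@@H]2OC(C)=O | intermediate
10 | (3R,4R)-4-acetoxy-6,8-dihydroxy-7-methoxy-3-methylisochroman-1-one | COc1c(O)cc2c(c1O)C(=O)O[C@H](C)[C@@H]2OC(C)=O | intermediate
11 | (3R,4R)-4,6,8-trihydroxy-7-methoxy-3-methylisochroman-1-one | COc1c(O)cc2c(c1O)C(=O)O[C@H](C)[C@@H]2O | intermediate
12 | (3R,4R)-4,8-dihydroxy-6-{[(3R,4S)-6,8-dihydroxy-7-methoxy-3-methyl-1-oxoisochroman-4-yl]oxy}-7-methoxy-3-methylisochroman-1-one | COc1c(O)cc2c(c1O)C(=O)O[C@H](C)[C@H]2Oc1cc2c(c(O)c1OC)C(=O)O[C@H](C)[C@@H]2O | target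

**Step count and risk**
Total steps: 7. Longest linear sequence: 7 (1 → 12; the last step joins two molecules of 11).

Three steps most likely to fail:

Step 7 (the proposed new step). The risks are growth beyond the dimer (trimer and higher, since the dimer still carries one C4–OH and one 6-OH), E2 loss of the activated C4 oxygen to the 3-methylisocoumarin, and a slow SN2 at the hindered benzylic centre. The fallback is known chemistry and replaces self-coupling by hetero-coupling of two differently protected halves; it sets out from 9 and 10 and comes back at 12. One portion of 9 is deacetylated (K2CO3 0.2 equiv, MeOH, 0 °C) to (3R,4R)-4-hydroxy-7-methoxy-6,8-bis(methoxymethoxy)-3-methylisochroman-1-one F1, which has the C4–OH but no acidic phenol. A second portion of 9 is taken only through the first stage of step 6 (3 M HCl in MeOH, 0 °C, stopped after MOM loss) and 10 is isolated, which has the 6-OH but no free alcohol. Standard Mitsunobu etherification of F1 (1.0 equiv) with 10 (1.2 equiv) (PPh3, DIAD, THF, 0 °C → rt) can then give only the cross product, (3R,4R)-4-acetoxy-8-hydroxy-7-methoxy-6-{[(3R,4S)-7-methoxy-6,8-bis(methoxymethoxy)-3-methyl-1-oxoisochroman-4-yl]oxy}-3-methylisochroman-1-one F2, with the same inversion at C4. Treatment with 3 M HCl in MeOH (0 → 45 °C, as in step 6) removes both MOM groups and the acetate and gives 12. This costs two more steps but has no statistical ceiling.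

Step 5. The risks are partial MOM loss under BF3·OEt2 followed by phenol oxidation, insufficient enantio- or syn-selectivity, and some exo (phthalide) product from the electron-rich styrene. The fallback changes the source of asymmetry from reagent control to resolution; it sets out from 8 and comes back at 9. Achiral PhI(OAc)2 (1.2 equiv), BF3·OEt2, AcOH, CH2Cl2, −78 → −40 °C gives the same cis acetate as a racemate, that is 9 together with its mirror image (3S,4S)-4-acetoxy-7-methoxy-6,8-bis(methoxymethoxy)-3-methylisochroman-1-one F3. Butanolysis with immobilised Candida antarctica lipase B (n-BuOH, MTBE, 40 °C) is expected, by the empirical rule for lipases and secondary benzylic esters, to cleave the (4S) ester F3 to (3S,4S)-4-hydroxy-7-methoxy-6,8-bis(methoxymethoxy)-3-methylisochroman-1-one F4 and leave 9. Compound 9 is separated by chromatography (50 % at most) and rejoins the route at step 6.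

Step 3. The risks are low turnover with this crowded, electron-rich acid and loss of the MOM group next to the carboxylate. The fallback builds the side chain before the carboxyl group; it sets out from 2, comes back at 8, and replaces steps 2–4. Sterically controlled C–H borylation of 2 ([Ir(OMe)(cod)]2, dtbpy, B2pin2 1 equiv, THF, 80 °C; C5 is the only unhindered C–H) gives 2-[4-methoxy-3,5-bis(methoxymethoxy)phenyl]-4,4,5,5-tetramethyl-1,3,2-dioxaborolane F5. Suzuki coupling with (E)-1-bromoprop-1-ene (Pd(dppf)Cl2, K3PO4, dioxane/H2O, 80 °C, alkene geometry retained) gives 2-methoxy-1,3-bis(methoxymethoxy)-5-[(E)-prop-1-en-1-yl]benzene F6. Directed ortho-lithiation next to OMOM (n-BuLi, THF, −40 → −20 °C) gives {3-methoxy-2,4-bis(methoxymethoxy)-6-[(E)-prop-1-en-1-yl]phenyl}lithium F7, which is added inversely to ClCO2Me at −78 °C to give 8.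

**Further compounds**
F1 | step 7 | (3R,4R)-4-hydroxy-7-methoxy-6,8-bis(methoxymethoxy)-3-methylisochroman-1-one | COCOc1cc2c(c(OCOC)c1OC)C(=O)O[C@H](C)[C@@H]2O
F2 | step 7 | (3R,4R)-4-acetoxy-8-hydroxy-7-methoxy-6-{[(3R,4S)-7-methoxy-6,8-bis(methoxymethoxy)-3-methyl-1-oxoisochroman-4-yl]oxy}-3-methylisochroman-1-one | COCOc1cc2c(c(OCOC)c1OC)C(=O)O[C@H](C)[C@H]2Oc1cc2c(c(O)c1OC)C(=O)O[C@H](C)[C@@H]2OC(C)=O
F3 | step 5 | (3S,4S)-4-acetoxy-7-methoxy-6,8-bis(methoxymethoxy)-3-methylisochroman-1-one | COCOc1cc2c(c(OCOC)c1OC)C(=O)O[C@@H](C)[C@H]2OC(C)=O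
F4 | step 5 | (3S,4S)-4-hydroxy-7-methoxy-6,8-bis(methoxymethoxy)-3-methylisochroman-1-one | COCOc1cc2c(c(OCOC)c1OC)C(=O)O[C@@H](C)[C@H]2O
F5 | step 3 | 2-[4-methoxy-3,5-bis(methoxymethoxy)phenyl]-4,4,5,5-tetramethyl-1,3,2-dioxaborolane | COCOc1cc(B2OC(C)(C)C(C)(C)O2)cc(OCOC)c1OC
F6 | step 3 | 2-methoxy-1,3-bis(methoxymethoxy)-5-[(E)-prop-1-en-1-yl]benzene | COCOc1cc(/C=C/C)cc(OCOC)c1OC
F7 | step 3 | {3-methoxy-2,4-bis(methoxymethoxy)-6-[(E)-prop-1-en-1-yl]phenyl}lithium | [Li]c1c(/C=C/C)cc(OCOC)c(OC)c1OCOC
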